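A direct plan would draw both rings from 2,6-dibromo-1,4-benzoquinone A1. Conjugate addition of a triisopropylsilyl bromide to A1 would give the mono-silylated tribromohydroquinone A2. The free phenol of A2 would then be added to the C–H position of a second molecule of A1, with re-aromatisation, to give the silyl-protected diaryl ether A3, and fluoride would free the third hydroxyl. Its weakest steps would be:
- the aryloxylation of the quinone C–H, because a hindered, weakly nucleophilic polybromophenoxide has no precedent in such an addition, and substitution at C–Br and quinone/hydroquinone redox exchange would compete;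
- the bromosilylation, because the carbon that takes the bromide and the oxygen that takes the silyl group would both have to be chosen correctly in one operation.

The route rests on an aryne disconnection of ring B, the 2,3,5-tribromo-4-hydroxyphenyl ring (primed locants): its ether oxygen at C-1' and its bromine at C-2' are neighbours, and C-2' lies next to the C-3' bromine. 3,5-Dibromo-4-methoxybenzyne, released from a 2-magnesiated aryl sulfonate, would take up the magnesium aryloxide of ring A (the benzene-1,4-diol ring) at C-1' and then electrophilic bromine at C-2' in one operation, forming the diaryl ether C–O bond and the fifth C–Br bond with the regiochemistry dictated by the C-3' bromine. No quinone, no addition to a quinone C–H and no bromosilylation would be needed; the three hydroxyls travel as methyl ethers and are freed together at the end.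

Key step: step 5

Assumption: 2,6-dibromoanisole and 2,5-dimethoxyphenol are taken as commercially available starting materials.

**Step 1**
Reactants: 1 2,6-dibromoanisole (1,3-dibromo-2-methoxybenzene)
Product: 3 3,5-dibromo-4-methoxyphenol, via aryl pinacol boronate 2 (not isolated)
Conditions: [Ir(OMe)(cod)]2 (1.5 mol%), 4,4'-di-tert-butyl-2,2'-bipyridine (3 mol%), B2pin2 (1.0 equiv), THF, 80 °C; then 30% H2O2, aq. NaOH, 0 °C → rt
Reagents that add atoms: bis(pinacolato)diboron, CC1(C)OB(OC1(C)C)B1OC(C)(C)C(C)(C)O1 (boron of 2 only); hydrogen peroxide, OO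
Why: Sterically controlled iridium-catalysed C–H borylation followed by oxidation of the C–B bond: C-4 is the only C–H of 1 without an ortho substituent, the aryl bromides are inert to the iridium catalyst, and peroxide converts C–B into C–OH by 1,2-aryl shift from boron to oxygen.

**Step 2**
Reactants: 3 3,5-dibromo-4-methoxyphenol
Product: 4 3,5-dibromo-2-iodo-4-methoxyphenol
Conditions: NIS (1.0 equiv), TsOH·H2O (10 mol%), MeCN, 0 °C → rt, dark
Reagents that add atoms: N-iodosuccinimide, O=C1CCC(=O)N1I
Why: Electrophilic aromatic iodination ortho to the free hydroxyl: the para position carries the methoxy group and the two ortho positions are equivalent, so one equivalent of the iodinating agent can only give 4, and the bulk of the first iodine should slow a second substitution.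

**Step 3**
Reactants: 4 3,5-dibromo-2-iodo-4-methoxyphenol
Product: 5 3,5-dibromo-2-iodo-4-methoxyphenyl 4-chlorobenzenesulfonate
Conditions: 4-ClC6H4SO2Cl (1.2 equiv), Et3N (1.5 equiv), DMAP (5 mol%), CH2Cl2, 0 °C → rt
Reagents that add atoms: 4-chlorobenzenesulfonyl chloride, O=S(=O)(Cl)c1ccc(Cl)cc1
Why: O-Sulfonylation of an acidic phenol under DMAP catalysis; the 4-chlorobenzenesulfonate is the leaving group established for magnesium-based aryne generation, stable to i-PrMgCl at −78 °C and expelled on warming.

**Step 4**
Reactants: 6 2,5-dimethoxyphenol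
Product: 7 2,4-dibromo-3,6-dimethoxyphenol (OH at C-1, Br at C-2 and C-4, OMe at C-3 and C-6)
Conditions: NBS (2.05 equiv), MeCN, −10 °C → rt
Reagents that add atoms: N-bromosuccinimide, O=C1CCC(=O)N1Br
Why: Electrophilic aromatic bromination governed by the free hydroxyl, the strongest donor: in the numbering of 6, C-4 (para) and C-6 (ortho) react, both also ortho to the C-5 methoxy group, whereas C-3 is meta to the hydroxyl and should stay C–H with two equivalents of NBS.

**Step 5**
Reactants: 5 3,5-dibromo-2-iodo-4-methoxyphenyl 4-chlorobenzenesulfonate; 7 2,4-dibromo-3,6-dimethoxyphenol (2.0 equiv)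
Product: 12 1,3-dibromo-2,5-dimethoxy-4-(2,3,5-tribromo-4-methoxyphenoxy)benzene, via magnesium aryloxide 8 (not isolated), via magnesiated aryl sulfonate 9 (not isolated), via 3,5-dibromo-4-methoxybenzyne 10 (not isolated), via aryloxy arylmagnesium chloride 11 (not isolated)
Conditions: 7, MeMgCl, LiCl, THF, 0 °C; then 5, i-PrMgCl (1.05 equiv), −78 °C → rt; then BrCCl2CCl2Br (1.5 equiv), −40 °C → rt
Reagents that add atoms: 1,2-dibromo-1,1,2,2-tetrachloroethane, ClC(Cl)(Br)C(Cl)(Cl)Br; methylmagnesium chloride, C[Mg]Cl, and isopropylmagnesium chloride, CC(C)[Mg]Cl (magnesium of 8, 9 and 11 only)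
Why: Proposed new method: three-component aryloxy-bromination of a 3-bromoaryne — iodine–magnesium exchange at C-2' of 5 (the iodine between the sulfonate and a bromine exchanges far faster than any C–Br bond at −78 °C) would give 9, which on warming should expel the 4-chlorobenzenesulfonate, a much better leaving group than the C-3' bromide, to form aryne 10; aryloxide 8 would add to C-1', and the arylmagnesium 11 so formed, persistent because no proton source is present, would be brominated at C-2' by halophilic attack on BrCCl2CCl2Br. The closest known reaction types are the addition of magnesium thiolates and amides to arynes made from 2-magnesiated aryl sulfonates with electrophilic quench of the resulting Grignard reagent, and the O-arylation of phenols by arynes; a hindered magnesium aryloxide combined with a bromine quench on a 3-haloaryne has not been shown. No ring is closed and no stereocentre is formed. The one selectivity needed is oxygen at C-1' and bromine at C-2': the inductively withdrawing C-3' bromine distorts the aryne so that C-1' is the flatter, more electrophilic carbon and the developing carbanion at C-2' lies next to bromine (aryne distortion model), and the hindered nucleophile also prefers C-1', whose other neighbour is a C–H. The aryl bromides of both partners should be inert to arylmagnesium species below room temperature, and 11, flanked by oxygen and bromine, is a stabilised carbanion that should not lose MgBrCl before the quench.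

**Step 6**
Reactants: 12 1,3-dibromo-2,5-dimethoxy-4-(2,3,5-tribromo-4-methoxyphenoxy)benzene
Product: 13 3,5-dibromo-2-(2,3,5-tribromo-4-hydroxyphenoxy)benzene-1,4-diol
Conditions: BBr3 (6 equiv), CH2Cl2, −78 °C → rt; then MeOH, aq. Na2S2O4 work-up
Reagents that add atoms: none
Why: Lewis-acid cleavage of aryl methyl ethers with BBr3 (boron coordinates each methoxy oxygen and bromide removes the methyl group by SN2); the diaryl ether and the C–Br bonds are inert, the reductive work-up should keep the bromohydroquinone from air oxidation, and no stereocentre is present.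

**Compound list**
1 | 2,6-dibromoanisole (1,3-dibromo-2-methoxybenzene) | COc1c(Br)cccc1Br | starting material
2 | 2-(3,5-dibromo-4-methoxyphenyl)-4,4,5,5-tetramethyl-1,3,2-dioxaborolane | COc1c(Br)cc(B2OC(C)(C)C(C)(C)O2)cc1Br | intermediate
3 | 3,5-dibromo-4-methoxyphenol | COc1c(Br)cc(O)cc1Br | intermediate
4 | 3,5-dibromo-2-iodo-4-methoxyphenol | COc1c(Br)cc(O)c(I)c1Br | intermediate
5 | 3,5-dibromo-2-iodo-4-methoxyphenyl 4-chlorobenzenesulfonate | COc1c(Br)cc(OS(=O)(=O)c2ccc(Cl)cc2)c(I)c1Br | intermediate
6 | 2,5-dimethoxyphenol | COc1ccc(OC)c(O)c1 | starting material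
7 | 2,4-dibromo-3,6-dimethoxyphenol | COc1cc(Br)c(OC)c(Br)c1O | intermediate
8 | chloromagnesium 2,4-dibromo-3,6-dimethoxyphenoxide | COc1cc(Br)c(OC)c(Br)c1O[Mg]Cl | intermediate
9 | [2,4-dibromo-6-(4-chlorophenylsulfonyloxy)-3-methoxyphenyl]magnesium chloride | COc1c(Br)cc(OS(=O)(=O)c2ccc(Cl)cc2)c([Mg]Cl)c1Br | intermediate
10 | 3,5-dibromo-4-methoxybenzyne (3,5-dibromo-4-methoxy-1,2-didehydrobenzene) | COC1=C(Br)C#CC=C1Br | intermediate
11 | [2,4-dibromo-6-(2,4-dibromo-3,6-dimethoxyphenoxy)-3-methoxyphenyl]magnesium chloride | COc1cc(Br)c(OC)c(Br)c1Oc1cc(Br)c(OC)c(Br)c1[Mg]Cl | intermediate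
12 | 1,3-dibromo-2,5-dimethoxy-4-(2,3,5-tribromo-4-methoxyphenoxy)benzene | COc1cc(Br)c(OC)c(Br)c1Oc1cc(Br)c(OC)c(Br)c1Br | intermediate
13 | 3,5-dibromo-2-(2,3,5-tribromo-4-hydroxyphenoxy)benzene-1,4-diol (achiral) | Oc1cc(Br)c(O)c(Br)c1Oc1cc(Br)c(O)c(Br)c1Br | target

Total step count: 6. Longest linear sequence: 5 steps (steps 1, 2, 3, 5, 6); step 4 makes the ring A fragment in parallel.

**Steps most likely to fail**

Step 5 (Proposed new method). The hindered magnesium aryloxide may be too slow to intercept the aryne, which would then be consumed by its own magnesiated precursor, or the adduct Grignard reagent may lose MgBrCl before the bromine quench. The fallback uses known chemistry, sets out from 7 and comes back to the route at 13.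
- Nucleophilic aromatic substitution of 7 on 3-bromo-4-fluorobenzaldehyde (K2CO3, DMF, 100 °C) would give 3-bromo-4-(2,4-dibromo-3,6-dimethoxyphenoxy)benzaldehyde F1.
- Baeyer–Villiger oxidation (mCPBA, CH2Cl2) would give 3-bromo-4-(2,4-dibromo-3,6-dimethoxyphenoxy)phenyl formate F2, methanolysed in the same operation (K2CO3, MeOH) to 3-bromo-4-(2,4-dibromo-3,6-dimethoxyphenoxy)phenol F3.
- Bromination of both positions ortho to the new free hydroxyl (Br2, AcOH, rt) would give 2,3,6-tribromo-4-(2,4-dibromo-3,6-dimethoxyphenoxy)phenol F4.
- BBr3 under the conditions of step 6 would cleave the two methyl ethers of F4 to give 13.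

Step 2. Iodination at a position flanked by hydroxyl and bromine may be sluggish, and substitution at the second ortho position may then compete. The fallback replaces electrophilic substitution by directed metalation, sets out from 3 and comes back at 4.
- Acylation of 3 (Boc2O, DMAP, MeCN) would give tert-butyl 3,5-dibromo-4-methoxyphenyl carbonate F5.
- Magnesiation between the carbonate oxygen and a bromine (TMPMgCl·LiCl, THF, 0 °C) would give [2,4-dibromo-6-(tert-butoxycarbonyloxy)-3-methoxyphenyl]magnesium chloride F6.
- Quenching with I2 would give tert-butyl 3,5-dibromo-2-iodo-4-methoxyphenyl carbonate F7, and TFA in CH2Cl2 would remove the carbonate to give 4.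

Step 1. The C–H borylation may stall, or the boronate may undergo protodeborylation before it is oxidised. The fallback is a classical sequence that sets out from 1 and comes back at 3; it relies on nitration going para to the methoxy group.
- Nitration para to the methoxy group (HNO3, AcOH/H2SO4, 0 °C) would give 1,3-dibromo-2-methoxy-5-nitrobenzene F8.
- Reduction (Fe, NH4Cl, EtOH/H2O, 70 °C) would give 3,5-dibromo-4-methoxyaniline F9.
- Diazotisation (NaNO2, aq. H2SO4, 0 °C) would give 3,5-dibromo-4-methoxybenzenediazonium hydrogen sulfate F10, hydrolysed (Cu2O, Cu(NO3)2, H2O, rt) to 3.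

**Further compounds**
F1 | step 5 | 3-bromo-4-(2,4-dibromo-3,6-dimethoxyphenoxy)benzaldehyde | O=Cc1ccc(Oc2c(OC)cc(Br)c(OC)c2Br)c(Br)c1
F2 | step 5 | 3-bromo-4-(2,4-dibromo-3,6-dimethoxyphenoxy)phenyl formate | O=COc1ccc(Oc2c(OC)cc(Br)c(OC)c2Br)c(Br)c1
F3 | step 5 | 3-bromo-4-(2,4-dibromo-3,6-dimethoxyphenoxy)phenol | Oc1ccc(Oc2c(OC)cc(Br)c(OC)c2Br)c(Br)c1
F4 | step 5 | 2,3,6-tribromo-4-(2,4-dibromo-3,6-dimethoxyphenoxy)phenol | Oc1c(Br)cc(Oc2c(OC)cc(Br)c(OC)c2Br)c(Br)c1Br
F5 | step 2 | tert-butyl 3,5-dibromo-4-methoxyphenyl carbonate | COc1c(Br)cc(OC(=O)OC(C)(C)C)cc1Br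
F6 | step 2 | [2,4-dibromo-6-(tert-butoxycarbonyloxy)-3-methoxyphenyl]magnesium chloride | COc1c(Br)cc(OC(=O)OC(C)(C)C)c([Mg]Cl)c1Br
F7 | step 2 | tert-butyl 3,5-dibromo-2-iodo-4-methoxyphenyl carbonate | COc1c(Br)cc(OC(=O)OC(C)(C)C)c(I)c1Br
F8 | step 1 | 1,3-dibromo-2-methoxy-5-nitrobenzene | COc1c(Br)cc([N+](=O)[O-])cc1Br
F9 | step 1 | 3,5-dibromo-4-methoxyaniline | COc1c(Br)cc(N)cc1Br
F10 | step 1 | 3,5-dibromo-4-methoxybenzenediazonium hydrogen sulfate | COc1c(Br)cc([N+]#N)cc1Br.OS(=O)(=O)[O-]
A1 | direct plan | 2,6-dibromo-1,4-benzoquinone | O=C1C=C(Br)C(=O)C(Br)=C1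
A2 | direct plan | 2,3,5-tribromo-4-(triisopropylsilyloxy)phenol | CC(C)[Si](Oc1c(Br)cc(O)c(Br)c1Br)(C(C)C)C(C)C
A3 | direct plan | 3,5-dibromo-2-[2,3,5-tribromo-4-(triisopropylsilyloxy)phenoxy]benzene-1,4-diol | CC(C)[Si](Oc1c(Br)cc(Oc2c(Br)c(O)c(Br)cc2O)c(Br)c1Br)(C(C)C)C(C)C
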